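Ring B (C5–C10) maps onto 2,6-dimethylbenzoquinone: its carbonyl carbons are C6 and C9, its methyls sit on C8 and C10, and C5=C10 is a dienophile; C1–C4 with the C3 oxygen form a 2-silyloxydiene. The route rests on one Diels–Alder reaction between the quinone C6-monoketal of (2R,3R)-butane-2,3-diol and the (Z)-silyl dienol ether of pent-1-en-3-one. It forms C4–C5 and C1–C10, closes ring A with oxygen on C3, and sets C10 (and C5, cis) under control of the twofold-symmetric ketal. Afterwards C9=O is methylenated, C4 is methylated, C5 is epimerised to the trans-decalin, and C3, C9 and the aryl ether are set on that rigid frame.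

Key step: step 4

Remark: positions are given in the terpenoid numbering of the target (ring A: C1–C5 and C10; ring B: C5–C10; C11 is the CH2 on C9; the target is 3R,5S,9R,10S). CIP letters of intermediates change with substitution although the geometry does not, so the SMILES are authoritative. 4-Methoxy-2,6-dimethylphenol is taken as a catalogue chemical, because direct ketalisation of a quinone with a diol is not dependable.

Step 1
Reactants: 1 4-methoxy-2,6-dimethylphenol
Product: 2 4,4-dimethoxy-2,6-dimethylcyclohexa-2,5-dien-1-one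
Conditions: PhI(OAc)2 (1.1 equiv), MeOH, 0 °C → rt
Reagents that add atoms: methanol, CO
Why: Oxidative dearomatisation of a 4-alkoxyphenol by a hypervalent iodine diacetate in methanol, in which the phenoxenium ion is trapped at the para carbon, is the standard entry to quinone monoketals, and the two flanking methyls leave no other site open.

Step 2
Reactants: 2 4,4-dimethoxy-2,6-dimethylcyclohexa-2,5-dien-1-one; 3 (2R,3R)-butane-2,3-diol
Product: 4 (2R,3R)-2,3,7,9-tetramethyl-1,4-dioxaspiro[4.5]deca-6,9-dien-8-one (fragment 1)
Conditions: BF3·OEt2 (0.2 equiv), DME, 0 °C → rt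
Reagents that add atoms: none
Why: Acid-catalysed transketalisation replaces both methoxy groups and is driven by closure of the five-membered dioxolane; the carbinol carbons are not touched, so the ketal stays 2R,3R and its twofold axis coincides with that of the dienone.

Step 3
Reactants: 5 pent-1-en-3-one
Product: 6 tert-butyldimethyl[(Z)-penta-1,3-dien-3-yloxy]silane (fragment 2)
Conditions: TBSOTf, Et3N, CH2Cl2, 0 °C → rt
Reagents that add atoms: tert-butyldimethylsilyl trifluoromethanesulfonate, CC(C)(C)[Si](C)(C)OS(=O)(=O)C(F)(F)F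
Why: Soft enolisation of the ethyl ketone with a silyl triflate and triethylamine should give the dienol ether with the methyl cis to oxygen (Z), the geometry that reaches the s-cis diene with the methyl pointing outwards.

Step 4
Reactants: 4 (2R,3R)-2,3,7,9-tetramethyl-1,4-dioxaspiro[4.5]deca-6,9-dien-8-one; 6 tert-butyldimethyl[(Z)-penta-1,3-dien-3-yloxy]silane
Product: 7 cis-fused adduct (4R,5S,10R): C2=C3 silyl enol ether (OTBS on C3); CH3 on C4 trans to H-5; C6 (2R,3R)-butane-2,3-diyl ketal; C7=C8(CH3)–C9=O enone; CH3 on C10 cis to H-5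
Conditions: Me2AlCl (1.2 equiv), CH2Cl2, −78 → −30 °C; then Et3N, H2O
Reagents that add atoms: none
Why: The electron-rich diene 6 and the Me2AlCl-complexed enone of 4 should combine in a concerted but asynchronous normal-demand Diels–Alder reaction, the known addition of 2-silyloxydienes to quinone monoketals: the diene carbon β to the silyloxy oxygen (C4) bonds first to C5, the β-carbon of the only enone carbonyl, and the CH2 terminus then closes onto the methyl-bearing C10. Ring A closes in this single suprafacial [4+2] event as a six-membered cyclohexene that already carries the C3 oxygen as the C2=C3 silyl enol ether. C5 and C10 are set cis by suprafacial addition to the ring alkene, and their absolute sense by the dioxolane: its twofold axis makes the two enone alkenes equivalent, and on the reacting alkene one ketal methyl leans towards C5 on one face, so the diene should add to the other face, which gives C10 as in the target. C4 follows from the endo placement of ring B and the Z geometry of 6, and is erased in step 7. The selectivity the step needs is facial, since regiochemistry is fixed by the silyloxy group and the single carbonyl; an adduct from the wrong face would be a diastereomer removable by chromatography, so enantiopurity does not depend on the level of induction.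

Step 5
Reactants: 7 cis-fused adduct (4R,5S,10R)
Product: 8 C9-methylidene triene (4R,5S,10R): as 7 but C9=CH2 in place of C9=O
Conditions: Ph3PCH3Br (3 equiv), KN(SiMe3)2 (2.8 equiv), toluene, 0 → 80 °C
Reagents that add atoms: methyltriphenylphosphonium bromide, C[P+](c1ccccc1)(c1ccccc1)c1ccccc1.[Br-]
Why: Wittig methylenation of the only free carbonyl; C9 has no α-hydrogen (C10 quaternary, C8 sp2) so the ylide cannot enolise it, C3 is still masked as its silyl enol ether, the ketal is inert to base, and hindered ketones of this kind are methylenated by the salt-free ylide on heating.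

Step 6
Reactants: 8 C9-methylidene triene (4R,5S,10R)
Product: 9 cis-fused C3 ketone (4R,5S,10R): CH3 on C4; C6 ketal; C7=C8–C9=CH2 diene
Conditions: Bu4NF, AcOH, THF, 0 °C
Reagents that add atoms: none
Why: Fluoride cleaves the Si–O bond and the buffered enolate is protonated to the C3 ketone; mineral acid is avoided because the ketal, now allylic to a diene, has become acid-labile, and any epimerisation of the C4 methine is irrelevant.

Step 7
Reactants: 9 cis-fused C3 ketone (4R,5S,10R)
Product: 10 cis-fused 4,4-dimethyl C3 ketone (5R,10R): C6 ketal; C7=C8–C9=CH2 diene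
Conditions: t-BuOK (1.1 equiv), MeI (1.5 equiv), t-BuOH/THF, 0 °C → rt
Reagents that add atoms: iodomethane, CI
Why: Thermodynamic enolate alkylation; under equilibrating alkoxide conditions a cis-fused decalin-3-one enolises towards the ring fusion and the more substituted C3=C4 enolate is favoured, so methyl iodide should quaternise C4 and erase its stereocentre, and nothing else in 9 is enolisable or electrophilic.

Step 8
Reactants: 10 cis-fused 4,4-dimethyl C3 ketone (5R,10R)
Product: 12 trans-fused (5S,10R)-4,4,8,10-tetramethyl-9-methylidene-7-ene-3,6-dione (H-5 trans to CH3-10), via cis-fused (5R,10R) dienedione 11 (not isolated)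
Conditions: 1 M HCl, THF, 40 °C
Reagents that add atoms: water, O
Why: Aqueous acid hydrolyses the dienyl ketal through a pentadienyl-stabilised oxocarbenium ion, and the freed C6 ketone should then epimerise C5 through its enol to the more stable trans-decalin, as 6-oxo-4,4,10-trimethyldecalins do; C5 is the only centre able to move because C4 and C10 are quaternary and C9 is sp2.

Step 9
Reactants: 12 trans-fused (5S,10R)-3,6-dione
Product: 13 (3R,5S,6S,10R)-4,4,8,10-tetramethyl-9-methylidene-7-ene-3,6-diol (3-OH equatorial and cis to CH3-10; 6-OH axial; the 6-epimer serves equally)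
Conditions: NaBH4 (3 equiv), CeCl3·7H2O, MeOH, −20 → 0 °C
Reagents that add atoms: none
Why: Luche reduction delivers hydride 1,2 to the dienone and to the saturated ketone; at C3 axial attack on the chair 4,4-dimethyl-3-ketone should give the equatorial 3R alcohol, the usual outcome for this substructure in trans-fused terpenoids, while at C6 attack anti to the two axial methyls gives a carbinol that is removed again in step 11.

Step 10
Reactants: 13 (3R,5S,6S,10R)-7,9(11)-diene-3,6-diol
Product: 15 (3R,5S,6S,9R,10S)-4,4,8,10-tetramethyl-7-ene-3,6,11-triol (CH2OH on C9 cis to CH3-10), via C11 B-alkyl-9-BBN adduct 14 (not isolated)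
Conditions: 9-BBN (4 equiv), THF, 0 °C → rt; then NaOH, H2O2, 0 °C → rt
Reagents that add atoms: hydrogen peroxide, OO
Why: Hydroboration–oxidation with the bulky 9-BBN puts boron on the terminal carbon of the 1,1-disubstituted alkene and leaves the trisubstituted C7=C8 alone, and hydrogen should reach C9 from the face opposite the axial C10 methyl, the sense expected for an exocyclic alkene next to an angular methyl in a trans-decalin; the free hydroxyls only consume extra reagent.

Step 11
Reactants: 15 (3R,5S,6S,9R,10S)-7-ene-3,6,11-triol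
Product: 16 (3R,5S,9R,10S)-3,11-dihydroxy-4,4,8,10-tetramethyl-7-en-6-one
Conditions: activated MnO2 (excess), CH2Cl2, rt
Reagents that add atoms: none
Why: MnO2 oxidises allylic alcohols selectively, so only the C6 carbinol should be converted into the enone while the saturated primary and secondary hydroxyls remain, and the neutral medium does not enolise the γ-position C9.

Step 12
Reactants: 16 (3R,5S,9R,10S)-3,11-dihydroxy-7-en-6-one; 17 umbelliferone (7-hydroxy-2H-chromen-2-one)
Product: 18 (3R,5S,9R,10S)-3-hydroxy-4,4,8,10-tetramethyl-11-(2-oxo-2H-chromen-7-yloxy)-7-en-6-one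
Conditions: PPh3, DIAD, THF, 0 °C → rt
Reagents that add atoms: none
Why: Mitsunobu etherification; the acidic phenol of 17 should displace the activated primary C11 oxygen, the hindered equatorial C3 hydroxyl beside the gem-dimethyl group does not compete, and the near-neutral medium avoids base-induced loss of the aryloxide through the dienolate.

Step 13
Reactants: 18 (3R,5S,9R,10S)-3-hydroxy-11-aryloxy-7-en-6-one
Product: 19 target CNP0363962.1: (3R,5S,9R,10S)-3-acetoxy-4,4,8,10-tetramethyl-11-(2-oxo-2H-chromen-7-yloxy)-7-en-6-one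
Conditions: Ac2O, pyridine, DMAP (cat.), CH2Cl2, rt
Reagents that add atoms: acetic anhydride, CC(=O)OC(C)=O
Why: Nucleophile-catalysed acylation of the remaining secondary alcohol proceeds with retention at C3, and pyridine/DMAP is too weak a base to enolise the enone or expel the aryloxide.

Compound list

1 | 4-methoxy-2,6-dimethylphenol | COc1cc(C)c(O)c(C)c1 | starting material
2 | 4,4-dimethoxy-2,6-dimethylcyclohexa-2,5-dien-1-one | COC1(OC)C=C(C)C(=O)C(C)=C1 | intermediate
3 | (2R,3R)-butane-2,3-diol | C[C@@H](O)[C@@H](C)O | starting material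
4 | (2R,3R)-2,3,7,9-tetramethyl-1,4-dioxaspiro[4.5]deca-6,9-dien-8-one (fragment 1) | CC1=CC2(O[C@H](C)[C@@H](C)O2)C=C(C)C1=O | intermediate
5 | pent-1-en-3-one | CCC(=O)C=C | starting material
6 | tert-butyldimethyl[(Z)-penta-1,3-dien-3-yloxy]silane (fragment 2) | C/C=C(\O[Si](C)(C)C(C)(C)C)C=C | intermediate
7 | cis-fused adduct (4R,5S,10R): C2=C3 TBS enol ether, CH3 on C4, C6 (2R,3R)-butanediyl ketal, C7=C8(CH3)–C9=O, CH3 on C10 cis to H-5 | CC(C)(C)[Si](C)(C)OC1=CC[C@@]2(C)C(=O)C(C)=CC3(O[C@H](C)[C@@H](C)O3)[C@H]2[C@H]1C | intermediate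
8 | C9-methylidene triene (4R,5S,10R): as 7 with C9=CH2 | CC(C)(C)[Si](C)(C)OC1=CC[C@@]2(C)C(=C)C(C)=CC3(O[C@H](C)[C@@H](C)O3)[C@H]2[C@H]1C | intermediate
9 | cis-fused C3 ketone (4R,5S,10R) with CH3 on C4, C6 ketal and C7=C8–C9=CH2 diene | O=C1CC[C@@]2(C)C(=C)C(C)=CC3(O[C@H](C)[C@@H](C)O3)[C@H]2[C@H]1C | intermediate
10 | cis-fused 4,4-dimethyl C3 ketone (5R,10R) with C6 ketal and diene | O=C1CC[C@@]2(C)C(=C)C(C)=CC3(O[C@H](C)[C@@H](C)O3)[C@H]2C1(C)C | intermediate
11 | cis-fused (5R,10R)-4,4,8,10-tetramethyl-9-methylidene-7-ene-3,6-dione | O=C1CC[C@@]2(C)C(=C)C(C)=CC(=O)[C@H]2C1(C)C | intermediate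
12 | trans-fused (5S,10R)-4,4,8,10-tetramethyl-9-methylidene-7-ene-3,6-dione | O=C1CC[C@@]2(C)C(=C)C(C)=CC(=O)[C@@H]2C1(C)C | intermediate
13 | (3R,5S,6S,10R)-4,4,8,10-tetramethyl-9-methylidene-7-ene-3,6-diol | O[C@@H]1CC[C@@]2(C)C(=C)C(C)=C[C@H](O)[C@@H]2C1(C)C | intermediate
14 | C11 B-alkyl-9-BBN adduct of 13 (3R,5S,6S,9R,10S) | O[C@@H]1CC[C@@]2(C)[C@H](CB3C4CCCC3CCC4)C(C)=C[C@H](O)[C@@H]2C1(C)C | intermediate
15 | (3R,5S,6S,9R,10S)-4,4,8,10-tetramethyl-7-ene-3,6,11-triol | O[C@@H]1CC[C@@]2(C)[C@H](CO)C(C)=C[C@H](O)[C@@H]2C1(C)C | intermediate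
16 | (3R,5S,9R,10S)-3,11-dihydroxy-4,4,8,10-tetramethyl-7-en-6-one | O[C@@H]1CC[C@@]2(C)[C@H](CO)C(C)=CC(=O)[C@@H]2C1(C)C | intermediate
17 | umbelliferone (7-hydroxy-2H-chromen-2-one) | O=c1ccc2ccc(O)cc2o1 | starting material
18 | (3R,5S,9R,10S)-3-hydroxy-4,4,8,10-tetramethyl-11-(2-oxo-2H-chromen-7-yloxy)-7-en-6-one | O[C@@H]1CC[C@@]2(C)[C@H](COc3ccc4ccc(=O)oc4c3)C(C)=CC(=O)[C@@H]2C1(C)C | intermediate
19 | CNP0363962.1, (3R,5S,9R,10S)-3-acetoxy-4,4,8,10-tetramethyl-11-(2-oxo-2H-chromen-7-yloxy)-7-en-6-one | CC(=O)O[C@@H]1CC[C@@]2(C)[C@H](COc3ccc4ccc(=O)oc4c3)C(C)=CC(=O)[C@@H]2C1(C)C | target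

Total step count: 13. Longest linear sequence: 12 steps (steps 1, 2 and 4–13, from 4-methoxy-2,6-dimethylphenol); step 3 is a one-step branch.

Steps most likely to fail

Step 4. The two small dioxolane methyls may discriminate the faces of C5=C10 only weakly, or the Lewis acid may ionise the ketal or strip the silyl group before cycloaddition. The fallback replaces auxiliary control by reagent control and sets out from 2 (with 6). Transketalisation of 2 with 2,2-dimethylpropane-1,3-diol (BF3·OEt2, DME) would give the achiral ketal 3,3,8,10-tetramethyl-1,5-dioxaspiro[5.5]undeca-7,10-dien-9-one F1. F1 and 6 are then combined under a chiral titanium Lewis acid made from BINOL and TiCl2(Oi-Pr)2 (4 Å molecular sieves, toluene, −20 °C), a catalyst class known for enantioselective Diels–Alder additions to achiral 1,4-quinone monoketals; the ligand enantiomer that gives the 10R adduct is chosen in a test with both. This would give the cis-fused adduct with the neopentyl glycol ketal F2. The operations of steps 5, 6 and 7 then give the C9-methylidene compound F3, the C3 ketone F4 and the 4,4-dimethyl ketone F5, and the hydrolysis of step 8 removes the achiral ketal and returns the route at 12.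

Step 7. Methylation may occur at C2, or twice, in place of clean quaternisation of the crowded C4. The fallback is a regiospecific dianion alkylation from 9. Claisen formylation at the only methylene α-carbon, C2 (HCO2Et, NaH, THF), would give the 2-hydroxymethylene ketone F6. Its dianion (2.2 equiv LiN(i-Pr)2, THF, −78 → 0 °C) is alkylated by MeI at the more basic α' carbon C4 to give the 4,4-dimethyl-2-hydroxymethylene ketone F7. Retro-Claisen deformylation (aq. NaOH, EtOH, reflux; the ketal tolerates base) then gives 10.

Step 12. Activation or displacement at the β-branched C11 carbinol may be slow, or the activated oxygen may be lost by elimination across C9–C11 towards the exocyclic dienone. The fallback forms the ether before the enone exists and sets out from 15. Selective sulfonylation of the primary hydroxyl (TsCl, pyridine, 0 °C) would give the C11 tosylate F8. SN2 displacement by the caesium salt of 17 (Cs2CO3, DMF, 70 °C), safe at this stage because no carbonyl acidifies C9–H, would give the C11 umbelliferyl ether 3,6-diol F9. Oxidation of its allylic C6 carbinol with MnO2 as in step 11 gives 18.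

Further compounds

F1 | step 4 | 3,3,8,10-tetramethyl-1,5-dioxaspiro[5.5]undeca-7,10-dien-9-one | CC1=CC2(OCC(C)(C)CO2)C=C(C)C1=O
F2 | step 4 | cis-fused adduct (4R,5S,10R) with the C6 2,2-dimethylpropane-1,3-diyl ketal | CC(C)(C)[Si](C)(C)OC1=CC[C@@]2(C)C(=O)C(C)=CC3(OCC(C)(C)CO3)[C@H]2[C@H]1C
F3 | step 4 | C9-methylidene derivative of F2 | CC(C)(C)[Si](C)(C)OC1=CC[C@@]2(C)C(=C)C(C)=CC3(OCC(C)(C)CO3)[C@H]2[C@H]1C
F4 | step 4 | cis-fused C3 ketone with the achiral C6 ketal | O=C1CC[C@@]2(C)C(=C)C(C)=CC3(OCC(C)(C)CO3)[C@H]2[C@H]1C
F5 | step 4 | cis-fused 4,4-dimethyl C3 ketone with the achiral C6 ketal | O=C1CC[C@@]2(C)C(=C)C(C)=CC3(OCC(C)(C)CO3)[C@H]2C1(C)C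
F6 | step 7 | 2-hydroxymethylene derivative of 9 (chelated enol) | O=C1/C(=C\O)C[C@@]2(C)C(=C)C(C)=CC3(O[C@H](C)[C@@H](C)O3)[C@H]2[C@H]1C
F7 | step 7 | 4,4-dimethyl-2-hydroxymethylene ketone | O=C1/C(=C\O)C[C@@]2(C)C(=C)C(C)=CC3(O[C@H](C)[C@@H](C)O3)[C@H]2C1(C)C
F8 | step 12 | C11 4-methylbenzenesulfonate of triol 15 | O[C@@H]1CC[C@@]2(C)[C@H](COS(=O)(=O)c3ccc(C)cc3)C(C)=C[C@H](O)[C@@H]2C1(C)C
F9 | step 12 | (3R,5S,6S,9R,10S)-11-(2-oxo-2H-chromen-7-yloxy)-7-ene-3,6-diol | O[C@@H]1CC[C@@]2(C)[C@H](COc3ccc4ccc(=O)oc4c3)C(C)=C[C@H](O)[C@@H]2C1(C)C
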